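Early on G adds to J quickly: in the east run, by 0.833 d, Q reads 70.0 % and D 13.4 %, and by 6.00 d D has faded to 0.8 % while Q has sunk to 57.6 %.

in all of them: J 14 mM
- north-east: G 7.6 mM; run made earlier
- east: G 39 mM; run made earlier
- noon: G 35.0 mM; time 6.0 d
- autumn: G 11.2 mM; time 6.0 d
- summer: G 56.0 mM; time 6.0 d
- north-east (time / d: Q / %, D / %): 1.67: 12.9, 1.2; 3.00: 11.9, 0; 5.00: 13.9, 1.3; 6.00: 14.8, 1.2
- east (time / d: Q / %, D / %): 0.833: 70.0, 13.4; 2.00: 60.4, 7.0; 4.00: 58.7, 1.3; 6.00: 57.6, 0.8

(readings scatter by 1 percentage point)
* which of these holds the largest part of the J at the end of noon (D / E / J / X / Q)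
* which of these holds the largest part of the J at the end of autumn (D / E / J / X / Q)
* which of these holds the largest part of the J at the end of summer (D / E / J / X / Q)
* amount of Q at the end of summer, in percent of the J charged

1. Q holds two G on each J, so we take two equivalents as the zero of our scale. The surplus is G charged per J charged, minus two; for summer it is 2.00. At zero, every J could stop at Q.
2. East has a surplus of 0.786. Its last reading leaves 41.6 % of the J in neither Q nor D. If that J took the whole surplus, it took 1.89 G each, as read. So we reckon that J leaving Q takes about two more G, passes through D, and ends in something unread.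
3. Our rule, for flasks with J at 14 mM and a surplus between zero and 2.00, is therefore that Q's share is one minus half the surplus. Noon has a surplus of 0.500, which gives Q about 75.0 %.
4. Autumn has a surplus of −1.20, so G is the limiting reagent. North-east, at −1.46, counts to about 60.5 % of J untouched, as read, if its G went to X and Q. The same count puts J in autumn 20.0 % above Q, so we name J.
5. Summer's surplus takes Q towards 0 %, but in our reckoning the last Q and the last G fade together. We guess Q stays under 10 percent and is still the largest of the five.

The forecast named Q, J and E, with 27 % of Q in summer: “E is largest”.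

The flasks give Q, J and Q, with 8.11 % of Q in summer.

    J + G → X + Z (k = 0.00980 M⁻¹ s⁻¹)
    G + Q → E + Z (k = 7.42 × 10⁻⁴ M⁻¹ s⁻¹)
    D → L (k = 1.59 × 10⁻⁵ s⁻¹)
    G + X → Q + Z (k = 0.0146 M⁻¹ s⁻¹)
    G + E → D + Z (k = 0.00697 M⁻¹ s⁻¹)

In summer J and X stood at 0 % and 0 % by 3.00 d; after that Q fell from 15.1 % to 8.11 % and L, made from D, rose from 75.9 % to 89.5 % by 6.00 d. Of the surplus of 2.00, two G per Q and one per E were still unspent, which is 4.29 % of the G, and the flask holds 4.29 %. The neighbour with 5.6 mM of J has a surplus of 8.00; two of it spent per J would leave 60.0 % of the G, and that flask holds 60 %.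

The runs are simulated with constants of no real substance; scatter was added.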